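The readings come from a simulation for substances that don't exist; noise was put on by code.

Count the target's half-lives.

in all of them: substrate 0.50 M; spent carrier 5 mol%

| flask | salt in the second phase | temperature | remark | time | volume of the second phase over the first |
|---|---|---|---|---|---|
| north | 2.5 equiv | 0 °C | the very flask that is asked about, followed so far |  |  |
| east | 2.5 equiv | −5 °C | run made earlier |  |  |
| flask | 2.50 equiv | 0 °C |  | 2.0 d | 0.50 |

| run | time / h | target / % | substrate / % |
|---|---|---|---|
| north | 4.00 | 55 | 46 |
| north | 10.0 | 76 | 12 |
| north | 20.0 | 76 | 2 |
| north | 30.0 | 65 | 2 |
| east | 4.00 | 38 | 59 |
| east | 10.0 | 69 | 33 |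
| east | 20.0 | 82 | 8 |
| east | 30.0 | 83 | 2 |

(scatter of a reading: 2 percentage points)

- in the second phase: salt in the second phase, spent salt in the second phase; everything else is in the first
- charges count per volume of the first phase; a concentration in a rate is the amount of a species over the volume of its own phase; every rate counts per litre of the first phase
- target that was removed still counts
- the numbers in the tables scatter with a standard deviation of 2 percentage points
- what may be going on: substrate + fresh carrier -> target + spent carrier; target -> over-reaction product; spent carrier + salt in the second phase <-> fresh carrier + spent salt in the second phase
- the earlier runs hold the two phases in the same ratio of volumes as the flask asked about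
- additions bring no volume worth counting

- autumn: at 2.0 d add substrate, 50.0% of the amount charged, then wait 50 h
- winter: change nothing and wait 50 h more
- dusk: at 2.0 d take out 90% of the target then present, then wait 50 h
- midnight: at 2.0 d raise the temperature by 25 K, then wait 50 h

1. target, in percent of the substrate first charged, at 2.0 d
2. the remedy with the largest gain of target, or "none" below 2 percentage points (autumn / winter / dusk / midnight / none)
3. target present, with what was taken out counted in, in percent of the substrate first charged, after autumn
4. target present, with what was taken out counted in, in percent of the substrate first charged, after midnight

**Two clocks.** In the north run, which is this flask followed so far, I read a substrate half-life of 3.10 h between 4.00 h and 10.0 h, a pseudo-first-order fall. Over the first 4.00 h the same reading gives 3.57 h, so I saw no separate clock from the carrier. Between 20.0 h and 30.0 h, with substrate at 2%, I read the half-life of the target, the time in which half of what stands passes on to over-reaction product, as 44.3 h.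

**Their ratio.** The ratio is 14.3, so I treated the flask as a charge that turns into target early and then decays, the longer clock over the difference of the two giving a factor 1.08 on the charge.

**My reckoning.** At 2.0 d the flask has stood 1.08 target half-lives, which gave me 50.8%. A wait of 50 h at 0 °C keeps 45.8% of the target, so I reckoned winter at −28 percentage points, dusk at −2.8 points and autumn at 47.8%, a change of −2.9 points, and I chose none. For midnight, the share that is neither target nor substrate at 30.0 h reads 2.20 times as much in the north run as in the east run, and I took this rough reading as my estimate of how far the target's clock speeds up from −5 °C to 0 °C. Compounding that ratio over the 5 such steps in a rise of 25 K gave me an estimated target half-life of 0.860 h, which leaves hardly any target after 50 h.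

The forecast gave 49% at 2.0 d, 45% after autumn and 0% after midnight, its first two below mine, and concluded: “None beats the present 49%, so best is none.”

**The flask.** At 48.0 h this flask held 50.3% target beside 49.7% over-reaction product. Autumn gave 47.9%, midnight 0%, and the choice was none, with autumn at −2.4 points and dusk at −2.8 points.

    substrate + fresh carrier → target + spent carrier (k = 13.7 M⁻¹ h⁻¹, Ea = 58.0 kJ mol⁻¹)
    target → over-reaction product (k = 0.0161 h⁻¹, Ea = 93.0 kJ mol⁻¹)
    spent carrier + salt in the second phase ⇌ fresh carrier + spent salt in the second phase (K = 0.790, k = 4.67 M⁻¹ h⁻¹, Ea = 58.0 kJ mol⁻¹, ΔH = 14.0 kJ mol⁻¹)
    (constants at 0 °C)

**Longer wait.** The same flask left until 5.0 d counts 2.71 target half-lives, so the reckoning gives 16.5% target. That flask held 15.8% target and 84.2% over-reaction product.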